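**Plan**
1. Retrosynthesis: the thiolactone carbonyl C1 is a single carbon between arene carbon C7a and S2 in the five-membered ring (C1, S2, C3, C3a, C7a). Cutting C7a–C1 and C1–S2 returns it as CO and leaves a C7a iodide and a C3 thiol.
2. Further cuts: C3–S (thioacetate opening of a trans aryl epoxide), C2′–C3′ (butyl onto an epoxy triflate), the epoxide oxygen (epoxidation of a cinnamyl-type alcohol), C3=C1′ (Wittig), then C7a–I, the formyl carbon and the prenyl group on a hydroquinone core.
3. Forward: 2,5-dibromohydroquinone is protected, prenylated and formylated through two bromine–lithium exchanges, then iodinated by directed lithiation. The side chain is grown (enoate, allylic alcohol, epoxy alcohol, pentyl epoxide, thioacetate, thiol), the thiolactone ring closes in step 12, and one acid step unmasks the target.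
4. Stereochemistry: the Sharpless epoxidation with D-(−)-tartrate fixes both centres. C1′ keeps that oxygen (R); C3 becomes S by one inversion when sulfur opens the epoxide and is not touched afterwards.

Key step: step 12

Remarks: target numbering is C1 (C=O), S2, C3, C3a, C4–C7, C7a, side chain C1′–C6′; Ar = 2-iodo-3,6-bis(methoxymethoxy)-4-(3-methylbut-2-en-1-yl)phenyl; MOM = methoxymethyl; TBS = tert-butyldimethylsilyl.
Assumption: thioacetic acid is taken to open trans-epoxide 20 at the benzylic carbon with inversion, the usual course for aryl alkyl epoxides under acid assistance.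

**Step 1**
Reactants: 1 2,5-dibromobenzene-1,4-diol (2,5-dibromohydroquinone)
Product: 2 1,4-dibromo-2,5-bis(methoxymethoxy)benzene
Conditions: MOMCl, i-Pr2NEt, CH2Cl2, 0 °C → rt
Reagents that add atoms: chloromethyl methyl ether (MOMCl), COCCl
Why: O-Alkylation of both phenols with the α-chloro ether under amine base (MOM ether formation) is routine and gives acetals that survive organolithiums, direct the later lithiation and leave under mild acid.

**Step 2**
Reactants: 2 1,4-dibromo-2,5-bis(methoxymethoxy)benzene; 3 1-bromo-3-methylbut-2-ene (prenyl bromide)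
Product: 6 1-bromo-2,5-bis(methoxymethoxy)-4-(3-methylbut-2-en-1-yl)benzene, via aryllithium 4 (not isolated), via arylcopper 5 (not isolated)
Conditions: n-BuLi (1.0 equiv), THF, −78 °C; CuBr·SMe2 (1.0 equiv), −78 → −40 °C; 3, −40 → 0 °C
Reagents that add atoms: prenyl bromide 3, CC(C)=CCBr
Why: Bromine–lithium exchange on the symmetric dibromide stops cleanly after one bromine at −78 °C and the arylcopper formed by transmetalation is alkylated by prenyl bromide at its primary carbon (copper-mediated allylic substitution), so the prenyl group is placed without any regiochemical choice on the ring.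

**Step 3**
Reactants: 6 1-bromo-2,5-bis(methoxymethoxy)-4-(3-methylbut-2-en-1-yl)benzene
Product: 9 2,5-bis(methoxymethoxy)-4-(3-methylbut-2-en-1-yl)benzaldehyde, via aryllithium 7 (not isolated), via lithium hemiaminal alkoxide 8 (not isolated)
Conditions: n-BuLi, THF, −78 °C; DMF, −78 → 0 °C; H2O
Reagents that add atoms: N,N-dimethylformamide, CN(C)C=O
Why: A second bromine–lithium exchange and formylation of the aryllithium with DMF (Bouveault-type aldehyde synthesis) put the future C3 carbon para to the prenyl group, the alkene and the acetals being inert to n-BuLi at −78 °C.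

**Step 4**
Reactants: 9 2,5-bis(methoxymethoxy)-4-(3-methylbut-2-en-1-yl)benzaldehyde
Product: 13 2-iodo-3,6-bis(methoxymethoxy)-4-(3-methylbut-2-en-1-yl)benzaldehyde (ArCHO), via lithium α-amino alkoxide 10 (not isolated), via ring-lithiated α-amino alkoxide 11 (not isolated), via iodinated α-amino alkoxide 12 (not isolated)
Conditions: LiN(Me)CH2CH2NMe2 (from Me2NCH2CH2NHMe and n-BuLi), THF, −20 °C; n-BuLi (3 equiv), −20 °C; I2, THF, −78 °C; aq. Na2S2O3
Reagents that add atoms: iodine, II
Why: Directed ortho-metalation: the aldehyde is masked in situ as a chelating lithium α-amino alkoxide which, together with the adjacent OMOM group, steers n-BuLi to the one ring hydrogen flanked by two directing groups (the future C7a), and iodine quench followed by hydrolysis returns the iodo aldehyde.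

**Step 5**
Reactants: 13 ArCHO; 14 ethyl (triphenylphosphoranylidene)acetate
Product: 15 ethyl (2E)-3-Ar-prop-2-enoate
Conditions: Ph3P=CHCO2Et, toluene, 90 °C
Reagents that add atoms: ethyl (triphenylphosphoranylidene)acetate 14, CCOC(=O)C=P(c1ccccc1)(c1ccccc1)c1ccccc1
Why: Wittig olefination with the stabilised ylide gives the (E)-enoate from the non-enolisable, di-ortho-substituted aldehyde and does not touch the aryl iodide.

**Step 6**
Reactants: 15 ethyl (2E)-3-Ar-prop-2-enoate
Product: 16 (2E)-3-Ar-prop-2-en-1-ol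
Conditions: i-Bu2AlH, CH2Cl2, −78 °C; aq. potassium sodium tartrate
Reagents that add atoms: none
Why: Hydride 1,2-reduction of the enoate with i-Bu2AlH at −78 °C gives the (E)-allylic alcohol and leaves aryl iodide, acetals and both alkenes intact.

**Step 7**
Reactants: 16 (2E)-3-Ar-prop-2-en-1-ol
Product: 17 [(2R,3R)-3-Ar-oxiran-2-yl]methanol
Conditions: Ti(OiPr)4 (cat.), D-(−)-diisopropyl tartrate, t-BuOOH, 4 Å molecular sieves, CH2Cl2, −20 °C
Reagents that add atoms: tert-butyl hydroperoxide, CC(C)(C)OO
Why: The Sharpless asymmetric epoxidation oxidises only the allylic alcohol (the prenyl alkene has no directing hydroxyl) and, with D-(−)-tartrate, turns (E)-3-arylallyl alcohols into (2R,3R)-epoxy alcohols, which sets C1′ as R and the benzylic centre in the configuration that sulfur will invert.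

**Step 8**
Reactants: 17 [(2R,3R)-3-Ar-oxiran-2-yl]methanol; 18 butylmagnesium chloride
Product: 20 (2R,3R)-2-Ar-3-pentyloxirane, via epoxy triflate 19 (not isolated)
Conditions: Tf2O, 2,6-lutidine, CH2Cl2, −78 °C; crude triflate, n-BuMgCl, CuBr·SMe2 (10 mol %), Et2O, −78 → −40 °C
Reagents that add atoms: butylmagnesium chloride 18, CCCC[Mg]Cl
Why: A primary alkyl triflate undergoes copper-catalysed substitution by the Grignard reagent at −78 °C (sp3–sp3 coupling) much faster than the epoxide is opened or the aryl iodide exchanged, so C2′–C3′ is formed while both stereocentres are left alone.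

**Step 9**
Reactants: 20 (2R,3R)-2-Ar-3-pentyloxirane
Product: 21 S-[(1S,2R)-1-Ar-2-hydroxyheptyl] ethanethioate
Conditions: AcSH (3 equiv), Et3N (0.3 equiv), toluene, 0 °C → rt, dark, under argon
Reagents that add atoms: thioacetic acid, CC(=O)S
Why: Acid-assisted thiolysis of an aryl alkyl epoxide: thioacetate attacks the benzylic carbon, which is activated by the arene and by hydrogen bonding of AcSH to the oxirane, in an SN2 opening with inversion that turns the (R) benzylic centre into the (1S) thioester and leaves the C2 oxygen with its configuration.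

**Step 10**
Reactants: 21 S-[(1S,2R)-1-Ar-2-hydroxyheptyl] ethanethioate
Product: 22 S-[(1S,2R)-1-Ar-2-(tert-butyldimethylsilyloxy)heptyl] ethanethioate
Conditions: TBSOTf, 2,6-lutidine, CH2Cl2, −78 °C
Reagents that add atoms: tert-butyldimethylsilyl trifluoromethanesulfonate (TBSOTf), CC(C)(C)[Si](C)(C)OS(=O)(=O)C(F)(F)F
Why: O-Silylation with the silyl triflate and 2,6-lutidine at −78 °C is faster than S-to-O acetyl migration and masks the hydroxyl so that it cannot capture the acyl group in step 12.

**Step 11**
Reactants: 22 S-[(1S,2R)-1-Ar-2-(tert-butyldimethylsilyloxy)heptyl] ethanethioate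
Product: 23 (1S,2R)-1-Ar-2-(tert-butyldimethylsilyloxy)heptane-1-thiol
Conditions: N2H4·H2O, degassed THF/MeOH, 0 °C; used without storage
Reagents that add atoms: none
Why: Hydrazinolysis of the thioester (acyl transfer to an α-effect nucleophile) frees the thiol without base strong enough to touch the silyl ether, the acetals, the aryl iodide or the benzylic stereocentre.

**Step 12**
Reactants: 23 (1S,2R)-1-Ar-2-(tert-butyldimethylsilyloxy)heptane-1-thiol; 24 carbon monoxide
Product: 25 (3S)-3-[(1R)-1-(tert-butyldimethylsilyloxy)hexyl]-4,7-bis(methoxymethoxy)-6-(3-methylbut-2-en-1-yl)-2-benzothiophen-1(3H)-one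
Conditions: Pd(OAc)2 (5 mol %), Xantphos (7.5 mol %), CO (1 atm), Et3N, toluene (0.01 M), 70 °C
Reagents that add atoms: carbon monoxide 24, [C-]#[O+]
Why: Pd(OAc)2 is reduced in situ to zerovalent palladium bound to Xantphos, which inserts into the C7a–I bond; CO coordination and migratory insertion give a divalent aroylpalladium iodide, the thiol (deprotonated by Et3N) replaces iodide, and C–S reductive elimination releases the thioester and returns zerovalent palladium. The closest known reaction type is the palladium-catalysed thiocarbonylation of aryl iodides with thiols and CO, run here intramolecularly in the manner of the carbonylative lactonisation of ortho-halobenzyl alcohols to phthalides. The ring (C1, S2, C3, C3a, C7a) closes in the 5-exo-trig mode at the acyl carbon, through reductive elimination from a six-membered acyl thiolato palladacycle. No stereocentre is formed; C3 and C1′ come in from 23, and the weak amine base and moderate temperature should leave the benzylic, sulfur-bearing C3–H unepimerised. The chemoselectivity needed is S-acylation rather than direct aryl–sulfur coupling, oligomerisation or catalyst arrest: direct coupling would have to form a four-membered benzothiete, so the arylpalladium thiolate can only go on by taking up CO, high dilution favours the intramolecular path, and the wide-bite-angle chelating Xantphos resists displacement by thiolate and speeds reductive elimination. The C1′ oxygen is silylated so that it cannot compete for the acyl group, and the prenyl alkene is too remote and too substituted for a Heck pathway.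

**Step 13**
Reactants: 25 (3S)-3-[(1R)-1-(tert-butyldimethylsilyloxy)hexyl]-4,7-bis(methoxymethoxy)-6-(3-methylbut-2-en-1-yl)-2-benzothiophen-1(3H)-one
Product: 26 asperglaucin A, (3S)-4,7-dihydroxy-3-[(1R)-1-hydroxyhexyl]-6-(3-methylbut-2-en-1-yl)-2-benzothiophen-1(3H)-one
Conditions: HCl (1.25 M in MeOH), THF, rt → 40 °C
Reagents that add atoms: none
Why: Acid-catalysed acetal exchange removes both phenolic MOM ethers and acid methanolysis removes the secondary silyl ether in one operation (global deprotection), and dilute methanolic HCl near room temperature should stay below the threshold for prenyl cyclisation and thioester methanolysis.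

**Compound list**
1 | 2,5-dibromobenzene-1,4-diol | Oc1cc(Br)c(O)cc1Br | starting material
2 | 1,4-dibromo-2,5-bis(methoxymethoxy)benzene | COCOc1cc(Br)c(OCOC)cc1Br | intermediate
3 | 1-bromo-3-methylbut-2-ene (prenyl bromide) | CC(C)=CCBr | starting material
4 | [4-bromo-2,5-bis(methoxymethoxy)phenyl]lithium | [Li]c1cc(OCOC)c(Br)cc1OCOC | intermediate
5 | [4-bromo-2,5-bis(methoxymethoxy)phenyl]copper | [Cu]c1cc(OCOC)c(Br)cc1OCOC | intermediate
6 | 1-bromo-2,5-bis(methoxymethoxy)-4-(3-methylbut-2-en-1-yl)benzene | CC(C)=CCc1cc(OCOC)c(Br)cc1OCOC | intermediate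
7 | [2,5-bis(methoxymethoxy)-4-(3-methylbut-2-en-1-yl)phenyl]lithium | [Li]c1cc(OCOC)c(CC=C(C)C)cc1OCOC | intermediate
8 | lithium (dimethylamino)[2,5-bis(methoxymethoxy)-4-(3-methylbut-2-en-1-yl)phenyl]methanolate | [Li]OC(N(C)C)c1cc(OCOC)c(CC=C(C)C)cc1OCOC | intermediate
9 | 2,5-bis(methoxymethoxy)-4-(3-methylbut-2-en-1-yl)benzaldehyde | O=Cc1cc(OCOC)c(CC=C(C)C)cc1OCOC | intermediate
10 | lithium α-amino alkoxide of 9 and N,N,N′-trimethylethylenediamine (racemic at the aminal carbon) | [Li]OC(N(C)CCN(C)C)c1cc(OCOC)c(CC=C(C)C)cc1OCOC | intermediate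
11 | 6-lithio derivative of 10 | [Li]OC(N(C)CCN(C)C)c1c([Li])c(OCOC)c(CC=C(C)C)cc1OCOC | intermediate
12 | 6-iodo derivative of 10 | [Li]OC(N(C)CCN(C)C)c1c(I)c(OCOC)c(CC=C(C)C)cc1OCOC | intermediate
13 | 2-iodo-3,6-bis(methoxymethoxy)-4-(3-methylbut-2-en-1-yl)benzaldehyde | O=Cc1c(I)c(OCOC)c(CC=C(C)C)cc1OCOC | intermediate
14 | ethyl (triphenylphosphoranylidene)acetate | CCOC(=O)C=P(c1ccccc1)(c1ccccc1)c1ccccc1 | starting material
15 | ethyl (2E)-3-[2-iodo-3,6-bis(methoxymethoxy)-4-(3-methylbut-2-en-1-yl)phenyl]prop-2-enoate | CCOC(=O)/C=C/c1c(I)c(OCOC)c(CC=C(C)C)cc1OCOC | intermediate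
16 | (2E)-3-[2-iodo-3,6-bis(methoxymethoxy)-4-(3-methylbut-2-en-1-yl)phenyl]prop-2-en-1-ol | OC/C=C/c1c(I)c(OCOC)c(CC=C(C)C)cc1OCOC | intermediate
17 | [(2R,3R)-3-[2-iodo-3,6-bis(methoxymethoxy)-4-(3-methylbut-2-en-1-yl)phenyl]oxiran-2-yl]methanol | OC[C@H]1O[C@@H]1c2c(I)c(OCOC)c(CC=C(C)C)cc2OCOC | intermediate
18 | butylmagnesium chloride | CCCC[Mg]Cl | starting material
19 | [(2R,3R)-3-Ar-oxiran-2-yl]methyl trifluoromethanesulfonate | FC(F)(F)S(=O)(=O)OC[C@H]1O[C@@H]1c2c(I)c(OCOC)c(CC=C(C)C)cc2OCOC | intermediate
20 | (2R,3R)-2-[2-iodo-3,6-bis(methoxymethoxy)-4-(3-methylbut-2-en-1-yl)phenyl]-3-pentyloxirane | CCCCC[C@H]1O[C@@H]1c2c(I)c(OCOC)c(CC=C(C)C)cc2OCOC | intermediate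
21 | S-[(1S,2R)-2-hydroxy-1-[2-iodo-3,6-bis(methoxymethoxy)-4-(3-methylbut-2-en-1-yl)phenyl]heptyl] ethanethioate | CCCCC[C@@H](O)[C@@H](SC(C)=O)c1c(I)c(OCOC)c(CC=C(C)C)cc1OCOC | intermediate
22 | S-[(1S,2R)-2-(tert-butyldimethylsilyloxy)-1-[2-iodo-3,6-bis(methoxymethoxy)-4-(3-methylbut-2-en-1-yl)phenyl]heptyl] ethanethioate | CCCCC[C@@H](O[Si](C)(C)C(C)(C)C)[C@@H](SC(C)=O)c1c(I)c(OCOC)c(CC=C(C)C)cc1OCOC | intermediate
23 | (1S,2R)-2-(tert-butyldimethylsilyloxy)-1-[2-iodo-3,6-bis(methoxymethoxy)-4-(3-methylbut-2-en-1-yl)phenyl]heptane-1-thiol | CCCCC[C@@H](O[Si](C)(C)C(C)(C)C)[C@@H](S)c1c(I)c(OCOC)c(CC=C(C)C)cc1OCOC | intermediate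
24 | carbon monoxide | [C-]#[O+] | starting material
25 | (3S)-3-[(1R)-1-(tert-butyldimethylsilyloxy)hexyl]-4,7-bis(methoxymethoxy)-6-(3-methylbut-2-en-1-yl)-2-benzothiophen-1(3H)-one | CCCCC[C@@H](O[Si](C)(C)C(C)(C)C)[C@H]1SC(=O)c2c(OCOC)c(CC=C(C)C)cc(OCOC)c21 | intermediate
26 | asperglaucin A, (3S)-4,7-dihydroxy-3-[(1R)-1-hydroxyhexyl]-6-(3-methylbut-2-en-1-yl)-2-benzothiophen-1(3H)-one | CCCCC[C@@H](O)[C@H]1SC(=O)c2c(O)c(CC=C(C)C)cc(O)c21 | target

**Step count and risks**
Total steps: 13. Longest linear sequence: 13 steps (1 → 26).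

Steps most likely to fail:

1. Step 9. Thioacetate may attack the non-benzylic oxirane carbon, which is less shielded than the di-ortho-substituted benzylic one. The benzylic C–O bond may also ionise and erode the inversion, or AcSH may add to the prenyl alkene by a radical chain. Fallback: the sulfur is introduced before the chain is extended, where titanium chelation enforces attack at C3. It sets out from epoxy alcohol 17: Ti(OiPr)4 and triphenylmethanethiol should open it at the benzylic carbon with inversion to the trityl sulfide diol F1. Selective sulfonylation of the primary hydroxyl (TsCl, Et3N, cat. Bu2SnO) gives the monotosylate F2, and K2CO3 in MeOH closes the terminal epoxide F3. n-BuMgCl 18 with catalytic CuBr·SMe2 opens F3 at its CH2 end to the hydroxy sulfide F4, and TBSOTf/2,6-lutidine gives the silyl ether F5. AgNO3/pyridine in MeOH followed by dithiothreitol removes the trityl group and returns to the route at thiol 23.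

2. Step 12. Thiolate may sequester palladium, the thiol may be oxidised to disulfide, or the aryl iodide may be reduced before CO is taken up. Fallback: carbonylation and ring closure are separated so that no free thiol meets the catalyst. It sets out from thioacetate 22: hydroxycarbonylation (Pd(OAc)2, Xantphos, CO, H2O, Et3N, DMF, 70 °C) should give the S-acetyl benzoic acid F6. Hydrazine hydrate frees the mercapto acid F7, and carbodiimide activation (EDC·HCl, cat. DMAP, CH2Cl2, 0 °C) closes the thiolactone by intramolecular S-acylation, returning to the route at 25.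

3. Step 13. Protic acid may cyclise the prenyl group onto the freed C7 phenol, or shift the acyl group from sulfur to the freed C1′ hydroxyl or to methanol. Fallback: the groups are removed in two stages by non-protic reagents, with the C1′ oxygen kept masked until the end. It sets out from 25: ZnBr2 with n-PrSH in CH2Cl2 at 0 °C should cleave both MOM ethers to the silyl-protected hydroquinone F8. HF·pyridine in THF/pyridine at 0 °C then removes the silyl ether and arrives at 26.

**Further compounds**
F1 | step 9 | (2R,3S)-3-Ar-3-(tritylsulfanyl)propane-1,2-diol | OC[C@@H](O)[C@@H](SC(c1ccccc1)(c1ccccc1)c1ccccc1)c1c(I)c(OCOC)c(CC=C(C)C)cc1OCOC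
F2 | step 9 | (2R,3S)-3-Ar-2-hydroxy-3-(tritylsulfanyl)propyl 4-methylbenzenesulfonate | Cc1ccc(cc1)S(=O)(=O)OC[C@@H](O)[C@@H](SC(c1ccccc1)(c1ccccc1)c1ccccc1)c1c(I)c(OCOC)c(CC=C(C)C)cc1OCOC
F3 | step 9 | (2R)-2-[(S)-Ar(tritylsulfanyl)methyl]oxirane | C1O[C@H]1[C@@H](SC(c2ccccc2)(c2ccccc2)c2ccccc2)c2c(I)c(OCOC)c(CC=C(C)C)cc2OCOC
F4 | step 9 | (1S,2R)-1-Ar-1-(tritylsulfanyl)heptan-2-ol | CCCCC[C@@H](O)[C@@H](SC(c1ccccc1)(c1ccccc1)c1ccccc1)c1c(I)c(OCOC)c(CC=C(C)C)cc1OCOC
F5 | step 9 | tert-butyl{[(1S,2R)-1-Ar-1-(tritylsulfanyl)heptan-2-yl]oxy}dimethylsilane | CCCCC[C@@H](O[Si](C)(C)C(C)(C)C)[C@@H](SC(c1ccccc1)(c1ccccc1)c1ccccc1)c1c(I)c(OCOC)c(CC=C(C)C)cc1OCOC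
F6 | step 12 | 2-[(1S,2R)-1-(acetylsulfanyl)-2-(tert-butyldimethylsilyloxy)heptyl]-3,6-bis(methoxymethoxy)-5-(3-methylbut-2-en-1-yl)benzoic acid | CCCCC[C@@H](O[Si](C)(C)C(C)(C)C)[C@@H](SC(C)=O)c1c(C(=O)O)c(OCOC)c(CC=C(C)C)cc1OCOC
F7 | step 12 | 2-[(1S,2R)-2-(tert-butyldimethylsilyloxy)-1-sulfanylheptyl]-3,6-bis(methoxymethoxy)-5-(3-methylbut-2-en-1-yl)benzoic acid | CCCCC[C@@H](O[Si](C)(C)C(C)(C)C)[C@@H](S)c1c(C(=O)O)c(OCOC)c(CC=C(C)C)cc1OCOC
F8 | step 13 | (3S)-3-[(1R)-1-(tert-butyldimethylsilyloxy)hexyl]-4,7-dihydroxy-6-(3-methylbut-2-en-1-yl)-2-benzothiophen-1(3H)-one | CCCCC[C@@H](O[Si](C)(C)C(C)(C)C)[C@H]1SC(=O)c2c(O)c(CC=C(C)C)cc(O)c21
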